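All runs were computed for substances that don't exist, noise included.

The time of reading, 1.5 h, lies beyond both earlier runs, which stop at 50.0 min, so the flasks have to be reckoned.

| flask | J | remark | time |
|---|---|---|---|
| green | 0.29 M | run made earlier |  |
| ochre | 0.75 M | run made earlier |  |
| elm | 0.58 M |  | 1.5 h |
| birch | 0.30 M |  | 1.5 h |
| oak | 0.20 M |  | 1.5 h |
| cedar | 0.40 M |  | 1.5 h |

| green: time / min | green: X / % | ochre: time / min | ochre: X / % |
|---|---|---|---|
| 10.0 | 2.7 | 4.00 | 0.9 |
| 20.0 | 5.7 | 6.00 | 1.4 |
| 25.0 | 6.2 | 12.0 | 4.5 |
| 40.0 | 11.0 | 25.0 | 7.3 |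
| 50.0 | 14.2 | 50.0 | 22.4 |

(scatter of a reading: 0.5 percentage points)

- what may be going on: J + 2 X -> 3 X; J -> X

* ranking by amount of X, in percent of the J charged, from high to low, at 1.5 h (elm / birch / oak / cedar)
* the amount of X, in percent of the J charged of the flask you put first, at 1.5 h
* the amount of X, in percent of the J charged of the flask you put last, at 1.5 h

Green's last reading gives a first-order constant k = 0.00306 min⁻¹, which I take for J → X, though green holds some of the other step too. But ochre, between its last two readings, loses J at 0.00711 min⁻¹ per unit of J, faster than k, at a mean X of 0.111 M. The autocatalytic step goes with the square of X, so the two steps run equal at Xc = 0.0969 M, the crossover amount of X, a reading with its scatter.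

J → X by itself turns 24.1% of a charge by 1.5 h. For oak that is 0.0482 M of X, below Xc, so I expect oak near that figure. Elm needs 16.7% to cross, which J → X by itself gives at 59.7 min, leaving 30.3 min, so I expect elm first but well short of complete.

The forecast says elm > cedar > birch > oak, with 97% and 25%; of elm it says “it passes 90% near 80 min”. On elm it differs from my reckoning.

The simulation gives elm > cedar > birch > oak, with 58.5% and 24.8%, so elm lies under the forecast.

    J + 2 X → 3 X (k = 0.330 M⁻² min⁻¹)
    J → X (k = 0.00290 min⁻¹)

In oak at 1.50 h, X is 0.0497 M, below Xc, and the computed rate of J → X over the autocatalytic step is 3.6. Elm stood at 15.1% at 0.750 h, below its crossing point, and at 58.5% at 1.50 h, with 42% of its J left.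

For the neighbour of oak charged with 0.80 M, crossing needs 12.1%, which J → X by itself gives at 42.2 min, earlier than in elm. It computes to 99.1% at 1.50 h, with 0.89% of its J left.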